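## Retrosynthetic overview

1. The target comes from global desilylation of its octakis(triisopropylsilyl) ether.
2. Both aryl–carbon bonds at C3 and C4 of the oxolane are made in one palladium-catalysed three-component syn-diarylation of a twofold-symmetric (2S,5S)-2,5-diaryl-2,5-dihydrofuran; a 3,5-bis(silyloxy)phenyl iodide adds first and a dihydrobenzofuran-4-boronate second.
3. The dihydrofuran comes from two Heck arylations of 2,3-dihydrofuran (asymmetric with an aryl triflate, then trans-selective with an aryl iodide); the oxolane ring itself is bought.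
4. The boronate comes from Miyaura borylation, acid epimerisation and an enantioselective rhodium-carbene C–H insertion that closes the benzofuran ring; the diazo precursor is built from a salicylaldehyde and an aryl Grignard reagent.
5. The arenes come from iridium-catalysed meta C–H borylation of silylated resorcinol and 3-bromophenol. Ring order: the benzofuran ring is closed first, the oxolane is substituted last.

Abbreviations: TIPS = triisopropylsilyl, TIPSO = triisopropylsilyloxy, Bpin = 4,4,5,5-tetramethyl-1,3,2-dioxaborolan-2-yl, ring D = the benzo ring of the dihydrobenzofuran.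

Assumption: (S)-BINAP is taken to give the (S)-2-aryl-2,3-dihydrofuran; if the sense is opposite, the mirror-image ligand is used and nothing else changes. In step 12, the Rh2(PTAD)4 enantiomer that furnishes the (3R) insertion product is the one used.

## Route

Step 1
Reactants: 1 resorcinol
Product: 2 1,3-bis(triisopropylsilyloxy)benzene
Conditions: TIPSCl (2.3 equiv), imidazole (5 equiv), DMF, 40 °C
Reagents that add atoms: chlorotriisopropylsilane, CC(C)[Si](Cl)(C(C)C)C(C)C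
Why: Imidazole-promoted silyl ether formation caps both phenols with groups bulky enough to shield every ortho C–H bond in the next step.

Step 2
Reactants: 2 1,3-bis(triisopropylsilyloxy)benzene
Product: 4 1-iodo-3,5-bis(triisopropylsilyloxy)benzene, via aryl pinacolboronate 3 (not isolated)
Conditions: [Ir(cod)OMe]2 (1.5 mol %), 4,4'-di-tert-butyl-2,2'-bipyridine (3 mol %), B2pin2 (1.0 equiv), THF, 80 °C; evaporate; then CuI (10 mol %), 1,10-phenanthroline (20 mol %), KI (1.5 equiv), MeOH/THF/H2O, air, 80 °C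
Reagents that add atoms: bis(pinacolato)diboron, CC1(C)OB(OC1(C)C)B1OC(C)(C)C(C)(C)O1 (boron of 3 only); potassium iodide, [K+].[I-]
Why: Sterically governed iridium-catalysed C–H borylation reaches only the one C–H bond without an ortho substituent (C5), and copper-mediated iododeboronation turns the boronate into the iodide in the same flask.

Step 3
Reactants: 5 4-methylphenol (p-cresol)
Product: 6 triisopropyl(4-methylphenoxy)silane
Conditions: TIPSCl (1.1 equiv), imidazole (2.5 equiv), DMF, rt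
Reagents that add atoms: chlorotriisopropylsilane, CC(C)[Si](Cl)(C(C)C)C(C)C
Why: Standard imidazole-promoted phenol silylation.

Step 4
Reactants: 6 triisopropyl(4-methylphenoxy)silane
Product: 7 [4-(bromomethyl)phenoxy]triisopropylsilane
Conditions: NBS (1.05 equiv), AIBN (5 mol %), PhCF3, 80 °C
Reagents that add atoms: N-bromosuccinimide, O=C1CCC(=O)N1Br
Why: Wohl–Ziegler radical bromination takes the benzylic methyl C–H bond, the weakest in the molecule.

Step 5
Reactants: 8 3-bromophenol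
Product: 9 (3-bromophenoxy)triisopropylsilane
Conditions: TIPSCl (1.1 equiv), imidazole (2.5 equiv), DMF, rt
Reagents that add atoms: chlorotriisopropylsilane, CC(C)[Si](Cl)(C(C)C)C(C)C
Why: Standard imidazole-promoted phenol silylation.

Step 6
Reactants: 9 (3-bromophenoxy)triisopropylsilane
Product: 11 3-bromo-5-(triisopropylsilyloxy)phenol, via aryl pinacolboronate 10 (not isolated)
Conditions: [Ir(cod)OMe]2 (1.5 mol %), 4,4'-di-tert-butyl-2,2'-bipyridine (3 mol %), B2pin2 (1.0 equiv), THF, 80 °C; then KHSO5 (as 2KHSO5·KHSO4·K2SO4, 1.1 equiv), acetone/H2O, rt, 15 min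
Reagents that add atoms: bis(pinacolato)diboron, CC1(C)OB(OC1(C)C)B1OC(C)(C)C(C)(C)O1 (boron of 10 only); potassium peroxymonosulfate, [K+].[O-]S(=O)(=O)OO
Why: C–H borylation occurs at the only position meta to both bromine and the silyloxy group, and one-pot oxidation of C–B to C–OH gives a resorcinol with its two oxygens already differentiated, the C–Br bond being inert to the iridium catalyst.

Step 7
Reactants: 11 3-bromo-5-(triisopropylsilyloxy)phenol; 12 formaldehyde (as paraformaldehyde)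
Product: 13 2-bromo-6-hydroxy-4-(triisopropylsilyloxy)benzaldehyde
Conditions: MgCl2 (2 equiv), Et3N (4 equiv), (CH2O)n (6 equiv), MeCN, 80 °C
Reagents that add atoms: none
Why: Casnati–Skattebøl ortho-formylation delivers formaldehyde within the magnesium phenoxide to the ortho carbon para to the silyloxy group (more electron-rich and not screened by the TIPS group), and a second formaldehyde oxidises the benzylic alkoxide to the aldehyde.

Step 8
Reactants: 13 2-bromo-6-hydroxy-4-(triisopropylsilyloxy)benzaldehyde; 7 [4-(bromomethyl)phenoxy]triisopropylsilane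
Product: 14 2-bromo-4-(triisopropylsilyloxy)-6-{[4-(triisopropylsilyloxy)phenyl]methoxy}benzaldehyde
Conditions: K2CO3 (1.5 equiv), acetone, 45 °C
Reagents that add atoms: none
Why: Williamson etherification of the acidic salicylaldehyde phenol with a reactive benzylic bromide under conditions that leave aryl TIPS ethers intact.

Step 9
Reactants: 4 1-iodo-3,5-bis(triisopropylsilyloxy)benzene; 14 2-bromo-4-(triisopropylsilyloxy)-6-{[4-(triisopropylsilyloxy)phenyl]methoxy}benzaldehyde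
Product: 16 racemic [2-bromo-4-(TIPSO)-6-{[4-(TIPSO)phenyl]methoxy}phenyl][3,5-bis(TIPSO)phenyl]methanol, via aryl Grignard reagent 15 (not isolated)
Conditions: 4 (1.3 equiv), iPrMgCl·LiCl (1.3 equiv), THF, −20 °C, 1 h; then 14, −78 → 0 °C; aq. NH4Cl
Reagents that add atoms: isopropylmagnesium chloride lithium chloride complex, CC(C)[Mg]Cl.[Li+].[Cl-] (magnesium and chlorine of 15 only)
Why: Iodine–magnesium exchange (Knochel) then Grignard 1,2-addition to the aldehyde, which is far faster than any exchange at the aryl bromide; the new carbinol centre is racemic and is erased in step 10.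

Step 10
Reactants: 16 racemic diarylmethanol
Product: 17 [2-bromo-4-(TIPSO)-6-{[4-(TIPSO)phenyl]methoxy}phenyl][3,5-bis(TIPSO)phenyl]methanone
Conditions: Dess–Martin periodinane (1.3 equiv), CH2Cl2, rt
Reagents that add atoms: none
Why: Dess–Martin oxidation of a benzhydrol to the diaryl ketone under neutral conditions tolerated by silyl ethers and the benzylic ether.

Step 11
Reactants: 17 diaryl ketone
Product: 18 {[2-bromo-4-(TIPSO)-6-{[4-(TIPSO)phenyl]methoxy}phenyl][3,5-bis(TIPSO)phenyl]methylidene}hydrazine (E/Z mixture)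
Conditions: N2H4·H2O (20 equiv), AcOH (0.2 equiv), EtOH, 90 °C, sealed tube
Reagents that add atoms: hydrazine, NN
Why: Acid-catalysed hydrazone condensation, run under forcing conditions because the carbonyl is flanked by two ortho substituents.

Step 12
Reactants: 18 hydrazone
Product: 20 (2S,3R)-4-bromo-3-[3,5-bis(TIPSO)phenyl]-6-(TIPSO)-2-[4-(TIPSO)phenyl]-2,3-dihydro-1-benzofuran (cis), via diaryldiazomethane 19 (not isolated)
Conditions: MnO2 (8 equiv), CH2Cl2, 0 °C, 1 h; filter under argon; then Rh2(PTAD)4 (1 mol %, antipode giving the (2S,3R) product), CH2Cl2, −20 °C → rt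
Reagents that add atoms: none
Why: Dehydrogenation of the hydrazone gives a donor/donor diazo compound whose rhodium carbene inserts into the ether-activated benzylic C–H bond through a five-membered transition state (intramolecular C–H insertion), the chiral carboxylate pocket setting C3 as R and the concerted insertion giving the cis ring (C2 S).

Step 13
Reactants: 20 cis-(2S,3R)-dihydrobenzofuran
Product: 21 (2R,3R)-4-bromo-3-[3,5-bis(TIPSO)phenyl]-6-(TIPSO)-2-[4-(TIPSO)phenyl]-2,3-dihydro-1-benzofuran (trans)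
Conditions: CF3CO2H (5 equiv), CH2Cl2, 0 °C → rt
Reagents that add atoms: none
Why: Acid reversibly ionises the C2–O bond (benzylic cation stabilised by the 4-silyloxyphenyl group) and re-closure gives the more stable trans isomer, so C2 becomes R while the catalyst-set C3 (R) is not touched.

Step 14
Reactants: 21 trans-(2R,3R)-4-bromodihydrobenzofuran
Product: 22 (2R,3R)-3-[3,5-bis(TIPSO)phenyl]-6-(TIPSO)-2-[4-(TIPSO)phenyl]-4-(4,4,5,5-tetramethyl-1,3,2-dioxaborolan-2-yl)-2,3-dihydro-1-benzofuran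
Conditions: Pd(OAc)2 (5 mol %), XPhos (10 mol %), B2pin2 (2 equiv), KOAc (3 equiv), 1,4-dioxane, 90 °C
Reagents that add atoms: bis(pinacolato)diboron, CC1(C)OB(OC1(C)C)B1OC(C)(C)C(C)(C)O1
Why: Miyaura borylation of the aryl bromide with a bulky biarylphosphine that copes with the one ortho substituent; no stereocentre is involved.

Step 15
Reactants: 23 hydroquinone
Product: 24 4-(triisopropylsilyloxy)phenol
Conditions: 23 (3 equiv), TIPSCl (1 equiv), imidazole (2 equiv), DMF, 0 °C → rt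
Reagents that add atoms: chlorotriisopropylsilane, CC(C)[Si](Cl)(C(C)C)C(C)C
Why: Statistical monosilylation, made selective by excess diol, which is washed out with water.

Step 16
Reactants: 24 4-(triisopropylsilyloxy)phenol
Product: 25 4-(triisopropylsilyloxy)phenyl trifluoromethanesulfonate
Conditions: (CF3SO2)2O (1.1 equiv), pyridine (2 equiv), CH2Cl2, 0 °C
Reagents that add atoms: trifluoromethanesulfonic anhydride, O=S(=O)(OS(=O)(=O)C(F)(F)F)C(F)(F)F
Why: Standard phenol triflation gives the electrophile needed for the cationic Heck pathway.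

Step 17
Reactants: 25 4-(triisopropylsilyloxy)phenyl trifluoromethanesulfonate; 26 2,3-dihydrofuran
Product: 27 (2S)-2-[4-(triisopropylsilyloxy)phenyl]-2,3-dihydrofuran
Conditions: Pd(OAc)2 (3 mol %), (S)-BINAP (6 mol %), 26 (5 equiv), 1,8-bis(dimethylamino)naphthalene (3 equiv), benzene, 40 °C; chromatography on Et3N-treated silica
Reagents that add atoms: none
Why: Hayashi asymmetric intermolecular Heck reaction, in which the cationic arylpalladium–BINAP complex adds the aryl group next to oxygen on one enantiotopic face and β-hydride elimination/re-insertion moves the double bond to the enol ether position, setting C2 as S.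

Step 18
Reactants: 28 4-iodophenol
Product: 29 (4-iodophenoxy)triisopropylsilane
Conditions: TIPSCl (1.1 equiv), imidazole (2.5 equiv), DMF, rt
Reagents that add atoms: chlorotriisopropylsilane, CC(C)[Si](Cl)(C(C)C)C(C)C
Why: Standard imidazole-promoted phenol silylation.

Step 19
Reactants: 27 (2S)-2-[4-(TIPSO)phenyl]-2,3-dihydrofuran; 29 (4-iodophenoxy)triisopropylsilane
Product: 30 (2S,5S)-2,5-bis[4-(triisopropylsilyloxy)phenyl]-2,5-dihydrofuran (trans)
Conditions: Pd(OAc)2 (5 mol %), PPh3 (10 mol %), Ag2CO3 (1.5 equiv), MeCN, 60 °C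
Reagents that add atoms: none
Why: Silver-promoted Heck arylation of the enol ether (Larock conditions) adds the aryl group next to oxygen on the face away from the existing C2 aryl group, and syn β-hydride elimination toward C3 without re-insertion leaves the 2,5-dihydrofuran, so the new centre is S and the product is the trans isomer.

Step 20
Reactants: 30 (2S,5S)-2,5-bis[4-(TIPSO)phenyl]-2,5-dihydrofuran; 4 1-iodo-3,5-bis(triisopropylsilyloxy)benzene; 22 dihydrobenzofuran-4-yl pinacolboronate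
Product: 31 (2R,3R)-3-[3,5-bis(TIPSO)phenyl]-4-{(2S,3S,4R,5S)-4-[3,5-bis(TIPSO)phenyl]-2,5-bis[4-(TIPSO)phenyl]oxolan-3-yl}-6-(TIPSO)-2-[4-(TIPSO)phenyl]-2,3-dihydro-1-benzofuran
Conditions: Pd(OAc)2 (10 mol %), P(2-furyl)3 (25 mol %), Ag2CO3 (1.5 equiv), H2O (5 equiv), THF, 50 °C; 30 (1.5 equiv), 4 (1.5 equiv); 22 (1.0 equiv) added over 8 h by syringe pump
Reagents that add atoms: none
Why: Proposed new method: a palladium-catalysed three-component syn-1,2-diarylation of an unstrained ring alkene, in which the cationic divalent arylpalladium species from 4 inserts C3=C4 of 30 with the aryl group going to the carbon whose neighbouring aryl group lies on the far face, so that palladium ends on a carbon whose two β-hydrogens are both anti (as in a norbornylpalladium species) and cannot undergo β-hydride elimination, then transmetalates with 22 and reductively eliminates with retention, which places the two new aryl groups cis, the resorcinol-type ring trans to its neighbour (C4 R) and the benzofuranyl ring cis to its neighbour (C3 S); because 30 is twofold-symmetric both faces are equivalent, and the opposite insertion sense has a syn hydrogen at C5 and leaves as a Heck product, not a diastereomer; the closest known reaction type is the aryl halide/norbornene/arylboronic acid three-component coupling (Heck insertion with Suzuki termination).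

Step 21
Reactants: 31 octakis(triisopropylsilyl) ether
Product: 32 5-[(2R,3R)-4-[(2S,3S,4R,5S)-4-(3,5-dihydroxyphenyl)-2,5-bis(4-hydroxyphenyl)oxolan-3-yl]-6-hydroxy-2-(4-hydroxyphenyl)-2,3-dihydro-1-benzofuran-3-yl]benzene-1,3-diol (CNP0202577.3)
Conditions: Bu4NF (12 equiv), AcOH (12 equiv), THF, 0 °C → rt, argon; reversed-phase chromatography
Reagents that add atoms: none
Why: Buffered fluoride desilylation removes all eight aryl silyl ethers without acid or hydrogenolysis, so the benzylic C–O bonds and all six stereocentres are untouched.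

## Compound list

1 | resorcinol | Oc1cccc(O)c1 | starting material
2 | 1,3-bis(triisopropylsilyloxy)benzene | CC(C)[Si](Oc1cccc(O[Si](C(C)C)(C(C)C)C(C)C)c1)(C(C)C)C(C)C | intermediate
3 | 2-[3,5-bis(triisopropylsilyloxy)phenyl]-4,4,5,5-tetramethyl-1,3,2-dioxaborolane | CC1(C)OB(OC1(C)C)c1cc(O[Si](C(C)C)(C(C)C)C(C)C)cc(O[Si](C(C)C)(C(C)C)C(C)C)c1 | intermediate
4 | 1-iodo-3,5-bis(triisopropylsilyloxy)benzene | Ic1cc(O[Si](C(C)C)(C(C)C)C(C)C)cc(O[Si](C(C)C)(C(C)C)C(C)C)c1 | intermediate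
5 | 4-methylphenol | Cc1ccc(O)cc1 | starting material
6 | triisopropyl(4-methylphenoxy)silane | Cc1ccc(O[Si](C(C)C)(C(C)C)C(C)C)cc1 | intermediate
7 | [4-(bromomethyl)phenoxy]triisopropylsilane | BrCc1ccc(O[Si](C(C)C)(C(C)C)C(C)C)cc1 | intermediate
8 | 3-bromophenol | Oc1cccc(Br)c1 | starting material
9 | (3-bromophenoxy)triisopropylsilane | Brc1cccc(O[Si](C(C)C)(C(C)C)C(C)C)c1 | intermediate
10 | 2-[3-bromo-5-(triisopropylsilyloxy)phenyl]-4,4,5,5-tetramethyl-1,3,2-dioxaborolane | CC1(C)OB(OC1(C)C)c1cc(Br)cc(O[Si](C(C)C)(C(C)C)C(C)C)c1 | intermediate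
11 | 3-bromo-5-(triisopropylsilyloxy)phenol | Oc1cc(Br)cc(O[Si](C(C)C)(C(C)C)C(C)C)c1 | intermediate
12 | formaldehyde (paraformaldehyde) | C=O | starting material
13 | 2-bromo-6-hydroxy-4-(triisopropylsilyloxy)benzaldehyde | O=Cc1c(O)cc(O[Si](C(C)C)(C(C)C)C(C)C)cc1Br | intermediate
14 | 2-bromo-4-(triisopropylsilyloxy)-6-{[4-(triisopropylsilyloxy)phenyl]methoxy}benzaldehyde | O=Cc1c(OCc2ccc(O[Si](C(C)C)(C(C)C)C(C)C)cc2)cc(O[Si](C(C)C)(C(C)C)C(C)C)cc1Br | intermediate
15 | [3,5-bis(triisopropylsilyloxy)phenyl]magnesium chloride (LiCl complex) | Cl[Mg]c1cc(O[Si](C(C)C)(C(C)C)C(C)C)cc(O[Si](C(C)C)(C(C)C)C(C)C)c1 | intermediate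
16 | racemic [2-bromo-4-(TIPSO)-6-{[4-(TIPSO)phenyl]methoxy}phenyl][3,5-bis(TIPSO)phenyl]methanol | OC(c1cc(O[Si](C(C)C)(C(C)C)C(C)C)cc(O[Si](C(C)C)(C(C)C)C(C)C)c1)c1c(OCc2ccc(O[Si](C(C)C)(C(C)C)C(C)C)cc2)cc(O[Si](C(C)C)(C(C)C)C(C)C)cc1Br | intermediate
17 | [2-bromo-4-(TIPSO)-6-{[4-(TIPSO)phenyl]methoxy}phenyl][3,5-bis(TIPSO)phenyl]methanone | O=C(c1cc(O[Si](C(C)C)(C(C)C)C(C)C)cc(O[Si](C(C)C)(C(C)C)C(C)C)c1)c1c(OCc2ccc(O[Si](C(C)C)(C(C)C)C(C)C)cc2)cc(O[Si](C(C)C)(C(C)C)C(C)C)cc1Br | intermediate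
18 | hydrazone of 17 (E/Z mixture) | NN=C(c1cc(O[Si](C(C)C)(C(C)C)C(C)C)cc(O[Si](C(C)C)(C(C)C)C(C)C)c1)c1c(OCc2ccc(O[Si](C(C)C)(C(C)C)C(C)C)cc2)cc(O[Si](C(C)C)(C(C)C)C(C)C)cc1Br | intermediate
19 | 1-bromo-2-{diazo[3,5-bis(TIPSO)phenyl]methyl}-5-(TIPSO)-3-{[4-(TIPSO)phenyl]methoxy}benzene | [N-]=[N+]=C(c1cc(O[Si](C(C)C)(C(C)C)C(C)C)cc(O[Si](C(C)C)(C(C)C)C(C)C)c1)c1c(OCc2ccc(O[Si](C(C)C)(C(C)C)C(C)C)cc2)cc(O[Si](C(C)C)(C(C)C)C(C)C)cc1Br | intermediate
20 | (2S,3R)-4-bromo-3-[3,5-bis(TIPSO)phenyl]-6-(TIPSO)-2-[4-(TIPSO)phenyl]-2,3-dihydro-1-benzofuran (cis) | Brc1cc(O[Si](C(C)C)(C(C)C)C(C)C)cc2c1[C@@H](c1cc(O[Si](C(C)C)(C(C)C)C(C)C)cc(O[Si](C(C)C)(C(C)C)C(C)C)c1)[C@@H](c1ccc(O[Si](C(C)C)(C(C)C)C(C)C)cc1)O2 | intermediate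
21 | (2R,3R)-4-bromo-3-[3,5-bis(TIPSO)phenyl]-6-(TIPSO)-2-[4-(TIPSO)phenyl]-2,3-dihydro-1-benzofuran (trans) | Brc1cc(O[Si](C(C)C)(C(C)C)C(C)C)cc2c1[C@@H](c1cc(O[Si](C(C)C)(C(C)C)C(C)C)cc(O[Si](C(C)C)(C(C)C)C(C)C)c1)[C@H](c1ccc(O[Si](C(C)C)(C(C)C)C(C)C)cc1)O2 | intermediate
22 | (2R,3R)-3-[3,5-bis(TIPSO)phenyl]-6-(TIPSO)-2-[4-(TIPSO)phenyl]-4-Bpin-2,3-dihydro-1-benzofuran | CC1(C)OB(OC1(C)C)c1cc(O[Si](C(C)C)(C(C)C)C(C)C)cc2c1[C@@H](c1cc(O[Si](C(C)C)(C(C)C)C(C)C)cc(O[Si](C(C)C)(C(C)C)C(C)C)c1)[C@H](c1ccc(O[Si](C(C)C)(C(C)C)C(C)C)cc1)O2 | intermediate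
23 | hydroquinone | Oc1ccc(O)cc1 | starting material
24 | 4-(triisopropylsilyloxy)phenol | Oc1ccc(O[Si](C(C)C)(C(C)C)C(C)C)cc1 | intermediate
25 | 4-(triisopropylsilyloxy)phenyl trifluoromethanesulfonate | FC(F)(F)S(=O)(=O)Oc1ccc(O[Si](C(C)C)(C(C)C)C(C)C)cc1 | intermediate
26 | 2,3-dihydrofuran | C1=COCC1 | starting material
27 | (2S)-2-[4-(triisopropylsilyloxy)phenyl]-2,3-dihydrofuran | C1=CO[C@H](c2ccc(O[Si](C(C)C)(C(C)C)C(C)C)cc2)C1 | intermediate
28 | 4-iodophenol | Oc1ccc(I)cc1 | starting material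
29 | (4-iodophenoxy)triisopropylsilane | Ic1ccc(O[Si](C(C)C)(C(C)C)C(C)C)cc1 | intermediate
30 | (2S,5S)-2,5-bis[4-(triisopropylsilyloxy)phenyl]-2,5-dihydrofuran | CC(C)[Si](Oc1ccc([C@H]2O[C@H](c3ccc(O[Si](C(C)C)(C(C)C)C(C)C)cc3)C=C2)cc1)(C(C)C)C(C)C | intermediate
31 | octakis(triisopropylsilyl) ether of the target (name in step 20) | CC(C)[Si](Oc1ccc([C@H]2O[C@H](c3ccc(O[Si](C(C)C)(C(C)C)C(C)C)cc3)[C@@H](c3cc(O[Si](C(C)C)(C(C)C)C(C)C)cc(O[Si](C(C)C)(C(C)C)C(C)C)c3)[C@H]2c2cc(O[Si](C(C)C)(C(C)C)C(C)C)cc3c2[C@@H](c2cc(O[Si](C(C)C)(C(C)C)C(C)C)cc(O[Si](C(C)C)(C(C)C)C(C)C)c2)[C@H](c2ccc(O[Si](C(C)C)(C(C)C)C(C)C)cc2)O3)cc1)(C(C)C)C(C)C | intermediate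
32 | CNP0202577.3 (name in step 21) | Oc1ccc([C@H]2O[C@H](c3ccc(O)cc3)[C@@H](c3cc(O)cc(O)c3)[C@H]2c2cc(O)cc3c2[C@@H](c2cc(O)cc(O)c2)[C@H](c2ccc(O)cc2)O3)cc1 | target

## Step count and risks

Total step count: 21. Longest linear sequence: 12 (steps 5–14, 20, 21, from 3-bromophenol).

Three steps most likely to fail:

Step 20 (the proposed new reaction). Risks are direct biaryl coupling of 4 with 22, the opposite insertion sense (Heck product), and slow transmetalation at a palladium centre flanked by two cis aryl groups. The fallback uses known chemistry, sets out from 30 (with 4 and 21) and returns at 31. Epoxidation of 30 (mCPBA, NaHCO3, CH2Cl2, 0 °C; both faces are equivalent) gives the trans-diaryl epoxide 2,4-bis[4-(TIPSO)phenyl]-3,6-dioxabicyclo[3.1.0]hexane F1. Copper-catalysed opening with Grignard reagent 15 (CuI 10 mol %, THF, −30 °C) occurs anti, at the epoxide carbon whose ring neighbour carries its aryl group on the epoxide face, and gives 4-[3,5-bis(TIPSO)phenyl]-2,5-bis[4-(TIPSO)phenyl]oxolan-3-ol F2, with the new aryl group trans to its neighbour. Dess–Martin oxidation gives the oxolan-3-one F3. The aryllithium from 21 (t-BuLi, THF, −78 °C, then CeCl3) adds to F3 to give the tertiary alcohol F4, which is acylated (KN(SiMe3)2, ClC(O)CO2Me) to the methyl oxalate F5. Radical deoxygenation (Bu3SnH, AIBN, toluene, 110 °C) delivers hydrogen to the planar benzylic radical from the face away from the two flanking aryl groups and gives 31.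

Step 12 (C–H insertion). The carbene carbon sits between an ortho bromine and an ortho benzyloxy group, so azine formation, low conversion or low ee are possible. The fallback sets out from 13 and returns at 21. Addition of 15 (2.2 equiv) to 13 gives 3-bromo-2-{hydroxy[3,5-bis(TIPSO)phenyl]methyl}-5-(TIPSO)phenol F6, and p-toluenesulfinic acid (CH2Cl2, rt) converts it into the sulfone 3-bromo-2-{[3,5-bis(TIPSO)phenyl](4-methylbenzenesulfonyl)methyl}-5-(TIPSO)phenol F7. Bromide 7 and thiolane give 1-{[4-(TIPSO)phenyl]methyl}thiolan-1-ium bromide F8. Cs2CO3 (CH2Cl2, rt) turns F7 into the ortho-quinone methide and F8 into the sulfur ylide, and their [4+1] annulation gives the trans-dihydrobenzofuran as a racemate. Preparative chiral HPLC separates 21 from its (2S,3S) enantiomer F9.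

Step 11 (hydrazone formation). Condensation at the di-ortho-substituted carbonyl may stall, or hydrazine may attack the silyl ethers on long heating. The fallback builds the C=N bond by carbanion addition instead; it sets out from 14 and returns at 18. Aqueous NH3/I2 (THF, rt) converts 14 into 2-bromo-4-(TIPSO)-6-{[4-(TIPSO)phenyl]methoxy}benzonitrile F10. Addition of 15 (CuBr 5 mol %, THF, 60 °C; MeOH quench) gives the N–H ketimine [2-bromo-4-(TIPSO)-6-{[4-(TIPSO)phenyl]methoxy}phenyl][3,5-bis(TIPSO)phenyl]methanimine F11. Transimination with anhydrous N2H4 (THF/EtOH, rt) gives 18.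

Further compounds
F1 | step 20 | 2,4-bis[4-(TIPSO)phenyl]-3,6-dioxabicyclo[3.1.0]hexane (aryl groups trans) | CC(C)[Si](Oc1ccc([C@H]2O[C@H](c3ccc(O[Si](C(C)C)(C(C)C)C(C)C)cc3)[C@H]3O[C@@H]23)cc1)(C(C)C)C(C)C
F2 | step 20 | 4-[3,5-bis(TIPSO)phenyl]-2,5-bis[4-(TIPSO)phenyl]oxolan-3-ol (hydroxyl trans to both neighbours) | CC(C)[Si](Oc1ccc([C@H]2O[C@H](c3ccc(O[Si](C(C)C)(C(C)C)C(C)C)cc3)[C@@H](c3cc(O[Si](C(C)C)(C(C)C)C(C)C)cc(O[Si](C(C)C)(C(C)C)C(C)C)c3)[C@@H]2O)cc1)(C(C)C)C(C)C
F3 | step 20 | 4-[3,5-bis(TIPSO)phenyl]-2,5-bis[4-(TIPSO)phenyl]oxolan-3-one | CC(C)[Si](Oc1ccc([C@H]2O[C@H](c3ccc(O[Si](C(C)C)(C(C)C)C(C)C)cc3)[C@@H](c3cc(O[Si](C(C)C)(C(C)C)C(C)C)cc(O[Si](C(C)C)(C(C)C)C(C)C)c3)C2=O)cc1)(C(C)C)C(C)C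
F4 | step 20 | tertiary alcohol from F3 and the aryllithium of 21 (carbinol configuration open) | CC(C)[Si](Oc1ccc([C@H]2O[C@H](c3ccc(O[Si](C(C)C)(C(C)C)C(C)C)cc3)[C@@H](c3cc(O[Si](C(C)C)(C(C)C)C(C)C)cc(O[Si](C(C)C)(C(C)C)C(C)C)c3)C2(O)c2cc(O[Si](C(C)C)(C(C)C)C(C)C)cc3c2[C@@H](c2cc(O[Si](C(C)C)(C(C)C)C(C)C)cc(O[Si](C(C)C)(C(C)C)C(C)C)c2)[C@H](c2ccc(O[Si](C(C)C)(C(C)C)C(C)C)cc2)O3)cc1)(C(C)C)C(C)C
F5 | step 20 | methyl oxalate of F4 | CC(C)[Si](Oc1ccc([C@H]2O[C@H](c3ccc(O[Si](C(C)C)(C(C)C)C(C)C)cc3)[C@@H](c3cc(O[Si](C(C)C)(C(C)C)C(C)C)cc(O[Si](C(C)C)(C(C)C)C(C)C)c3)C2(OC(=O)C(=O)OC)c2cc(O[Si](C(C)C)(C(C)C)C(C)C)cc3c2[C@@H](c2cc(O[Si](C(C)C)(C(C)C)C(C)C)cc(O[Si](C(C)C)(C(C)C)C(C)C)c2)[C@H](c2ccc(O[Si](C(C)C)(C(C)C)C(C)C)cc2)O3)cc1)(C(C)C)C(C)C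
F6 | step 12 | 3-bromo-2-{hydroxy[3,5-bis(TIPSO)phenyl]methyl}-5-(TIPSO)phenol | Oc1cc(O[Si](C(C)C)(C(C)C)C(C)C)cc(Br)c1C(O)c1cc(O[Si](C(C)C)(C(C)C)C(C)C)cc(O[Si](C(C)C)(C(C)C)C(C)C)c1
F7 | step 12 | 3-bromo-2-{[3,5-bis(TIPSO)phenyl](4-methylbenzenesulfonyl)methyl}-5-(TIPSO)phenol | Cc1ccc(cc1)S(=O)(=O)C(c1cc(O[Si](C(C)C)(C(C)C)C(C)C)cc(O[Si](C(C)C)(C(C)C)C(C)C)c1)c1c(O)cc(O[Si](C(C)C)(C(C)C)C(C)C)cc1Br
F8 | step 12 | 1-{[4-(TIPSO)phenyl]methyl}thiolan-1-ium bromide | CC(C)[Si](Oc1ccc(C[S+]2CCCC2)cc1)(C(C)C)C(C)C.[Br-]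
F9 | step 12 | (2S,3S) enantiomer of 21 | Brc1cc(O[Si](C(C)C)(C(C)C)C(C)C)cc2c1[C@H](c1cc(O[Si](C(C)C)(C(C)C)C(C)C)cc(O[Si](C(C)C)(C(C)C)C(C)C)c1)[C@@H](c1ccc(O[Si](C(C)C)(C(C)C)C(C)C)cc1)O2
F10 | step 11 | 2-bromo-4-(TIPSO)-6-{[4-(TIPSO)phenyl]methoxy}benzonitrile | N#Cc1c(OCc2ccc(O[Si](C(C)C)(C(C)C)C(C)C)cc2)cc(O[Si](C(C)C)(C(C)C)C(C)C)cc1Br
F11 | step 11 | [2-bromo-4-(TIPSO)-6-{[4-(TIPSO)phenyl]methoxy}phenyl][3,5-bis(TIPSO)phenyl]methanimine | N=C(c1cc(O[Si](C(C)C)(C(C)C)C(C)C)cc(O[Si](C(C)C)(C(C)C)C(C)C)c1)c1c(OCc2ccc(O[Si](C(C)C)(C(C)C)C(C)C)cc2)cc(O[Si](C(C)C)(C(C)C)C(C)C)cc1Br
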